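**Retrosynthetic overview**

1. Ring numbering used throughout: C1 = quaternary carbinol carbon (bears CH2OBz), C2 = ketone carbon, C3=C4 = alkene, C5 = CHOH, C6 = CHOBz.
2. Enabling feature: C2, C1 and C6 are three contiguous oxygen-bearing ring carbons, a hidden dihydroxyacetone. With C1 at the ketone level, C2 and C6 are both nucleophilic α-carbons, and C3–C4–C5 is a hidden acrolein (C3 = β-carbon, C5 = formyl carbon).
3. Key disconnection: C2–C3 (Michael) and C5–C6 (aldol) in one amine-catalysed α,α'-[3+3] annulation of 2-phenyl-1,3-dioxan-5-one with 2-(phenylselanyl)acrolein. The 1,3-dioxane ring ties O–C2 to O–C6, so the product is a 2,4-dioxabicyclo[3.3.1]nonan-9-one with non-enolisable bridgeheads. Selenium on C4 is the latent C3=C4 alkene.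
4. After the key step: selenoxide elimination (C3=C4), methylene transfer to the C1 ketone, benzoate opening of the oxirane (C1 centre, CH2OBz), acetal removal, allylic oxidation at C2, benzoylation at O6, desilylation at O5.
5. Ring order: 1,3-dioxane (in the starting material, temporary), carbocycle (key step), spiro-oxirane (temporary). Oxirane and dioxane are both opened again before the end.

Key step: step 3

Remark: the selenium-bearing carbon of the intermediates between the key step and the selenoxide elimination is drawn exo; its configuration has no consequence, because that centre becomes sp2.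

**Step 1**
Reactants: 1 cis-2-phenyl-1,3-dioxan-5-ol (1,3-O-benzylideneglycerol)
Product: 2 2-phenyl-1,3-dioxan-5-one
Conditions: IBX (1.5 equiv), EtOAc, 80 °C
Reagents that add atoms: none
Why: Hypervalent-iodine oxidation of a secondary alcohol under neutral conditions leaves the benzylidene acetal untouched and removes the only variable stereocentre of 1.

**Step 2**
Reactants: 3 acrolein (prop-2-enal)
Product: 5 2-(phenylselanyl)prop-2-enal, via 3-chloro-2-(phenylselanyl)propanal 4 (not isolated)
Conditions: PhSeCl, CH2Cl2, −78 to 0 °C; then Et3N, 0 °C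
Reagents that add atoms: benzeneselenenyl chloride, Cl[Se]c1ccccc1
Why: Electrophilic selenenylation of the enal (selenium at the α-carbon, chloride at the β-carbon) followed by E1cB dehydrochlorination is the selenium counterpart of the bromination–dehydrobromination route to 2-haloacroleins.

**Step 3**
Reactants: 2 2-phenyl-1,3-dioxan-5-one; 5 2-(phenylselanyl)prop-2-enal
Product: 7 (1R,3S,5S,6S,7R)-6-hydroxy-3-phenyl-7-(phenylselanyl)-2,4-dioxabicyclo[3.3.1]nonan-9-one, via Michael adduct keto aldehyde 6 (not isolated)
Conditions: D-proline (30 mol %), DMF, 4 °C to rt; 5 added slowly to 2 (2 equiv)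
Reagents that add atoms: none
Why: Proposed new method: D-proline turns 2 into its enamine, which adds through the α-carbon to the CH2 terminus of 5 (Michael addition, new bond C2–C3); the keto aldehyde 6 so formed is taken up again as the enamine of the still free α'-carbon, which attacks the tethered formyl group (intramolecular aldol addition, new bond C5–C6), and hydrolysis releases 7 and the catalyst. The closest known reaction types are the α,α'-annulation of cyclic ketone enamines with acrolein to bicyclo[3.3.1]nonan-9-ones, the amine-catalysed asymmetric Michael–aldol [3+3] annulation of cyclic ketones with β,γ-unsaturated α-keto esters, and the proline-catalysed aldol and Michael additions of 1,3-dioxan-5-ones; their merger on a dioxanone and a 2-selanyl enal is what is new. The only ring that closes is the carbocycle, in the 6-(enolendo)-exo-trig mode. The Michael-derived bridgehead is set by catalyst and ring together: the acceptor, hydrogen-bonded to the carboxyl group, is delivered on the carboxyl-bearing face of the anti enamine (the sense known from proline-catalysed aldol and Michael additions of cyclic ketones, which on this model gives the (R) centre with D-proline) and it enters axially, trans to the equatorial phenyl group, which fixes the acetal carbon relative to it, while the second bridgehead follows because the three-atom tether can reach only the same axial face. The carbinol centre is set by the closed, hydrogen-bonded aldol transition state, in which the formyl oxygen lies gauche to the enamine nitrogen and the tether holds the formyl substituent axial, so OH ends axial on the new ring and anti to the neighbouring bridgehead C–O bond (the trans C5/C6 relation of the target); the selenium-bearing centre stays epimerisable in 6, should settle exo away from the endo acetal hydrogen, and is erased in step 5. The step needs 1,4- over 1,2-addition, a single annulation and no dehydration: aldol addition to the enal carbonyl is reversible under proline catalysis whereas the Michael addition is not, the selanyl group stabilises the developing α-carbanion and makes the formyl group of 6 more electrophilic, and both α-carbons of 7 are bridgeheads, so enolisation, β-elimination and aromatisation are blocked by Bredt's rule.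

**Step 4**
Reactants: 7 seleno ketol
Product: 8 (1R,3S,5S,6S,7R)-6-[(tert-butyldimethylsilyl)oxy]-3-phenyl-7-(phenylselanyl)-2,4-dioxabicyclo[3.3.1]nonan-9-one
Conditions: TBSOTf, 2,6-lutidine, CH2Cl2, −78 to 0 °C
Reagents that add atoms: tert-butyldimethylsilyl triflate, CC(C)(C)[Si](C)(C)OS(=O)(=O)C(F)(F)F
Why: Silyl triflate silylation under weakly basic conditions protects the hindered axial alcohol without retro-aldol cleavage, and no silyl enol ether can form because both α-carbons are bridgeheads.

**Step 5**
Reactants: 8 silyl ether selenide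
Product: 10 (1S,3S,5R,8R)-8-[(tert-butyldimethylsilyl)oxy]-3-phenyl-2,4-dioxabicyclo[3.3.1]non-6-en-9-one, via selenoxide 9 (not isolated)
Conditions: mCPBA (1.0 equiv), CH2Cl2, −78 °C; then i-Pr2NH, −78 °C to rt
Reagents that add atoms: mCPBA, O=C(OO)c1cccc(Cl)c1 (its oxygen atom is held by 9 only)
Why: Selenoxide syn elimination after chemoselective low-temperature oxidation at selenium goes only towards the CH2 group, because the hydrogen on the silyloxy-bearing carbon is trans to selenium and that direction would give an enol ether anyway.

**Step 6**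
Reactants: 10 bicyclic enone-free ketone
Product: 11 (1S,3S,5R,8R,9S)-8-[(tert-butyldimethylsilyl)oxy]-3-phenylspiro[2,4-dioxabicyclo[3.3.1]non-6-ene-9,2'-oxirane] (oxirane oxygen syn to the cyclohexene bridge, CH2 over the dioxane ring)
Conditions: Me3SI, NaH, DMSO/THF, 0 °C
Reagents that add atoms: trimethylsulfonium iodide, C[S+](C)C.[I-]
Why: In this Corey–Chaykovsky epoxidation of a non-enolisable ketone the methylide enters axially with respect to the 1,3-dioxan-5-one ring, over the two ring oxygen atoms (the intrinsically preferred trajectory and the only open one, since the pseudoaxial OTBS group covers the other face), so the oxirane oxygen ends syn to the C5 oxygen and the C1 configuration of the target is set.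

**Step 7**
Reactants: 11 spiro-oxirane
Product: 12 [(1S,3S,5R,8R,9S)-8-[(tert-butyldimethylsilyl)oxy]-9-hydroxy-3-phenyl-2,4-dioxabicyclo[3.3.1]non-6-en-9-yl]methyl benzoate
Conditions: PhCO2H (3 equiv), PhCO2Cs (0.5 equiv), DMF, 90 °C
Reagents that add atoms: benzoic acid, O=C(O)c1ccccc1
Why: SN2 opening of a 2,2-disubstituted oxirane by carboxylate at the CH2 carbon leaves the quaternary centre untouched and gives the primary benzoate and the free tertiary alcohol at once, with the benzoic acid buffer protonating the alkoxide before silyl or acyl migration.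

**Step 8**
Reactants: 12 bicyclic hydroxy benzoate
Product: 13 [(1S,2R,5R,6S)-5-[(tert-butyldimethylsilyl)oxy]-1,2,6-trihydroxycyclohex-3-en-1-yl]methyl benzoate
Conditions: AcOH/THF/H2O (4:1:1), 40 °C
Reagents that add atoms: none
Why: Acid-catalysed acetal hydrolysis, helped by the release of bicyclic strain as the freed cyclohexene flips to the conformer with its oxygen substituents equatorial, is mild enough to keep the secondary TBS ether and the benzoate.

**Step 9**
Reactants: 13 triol
Product: 14 [(1R,5R,6S)-5-[(tert-butyldimethylsilyl)oxy]-1,6-dihydroxy-2-oxocyclohex-3-en-1-yl]methyl benzoate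
Conditions: activated MnO2 (excess), CH2Cl2, rt
Reagents that add atoms: none
Why: Allylic oxidation with MnO2 is chemoselective because C2–OH is the only free allylic hydroxyl (O5 is silylated, C6–OH is not allylic, C1–OH is tertiary).

**Step 10**
Reactants: 14 hydroxy enone
Product: 15 [(1R,5R,6S)-6-(benzoyloxy)-5-[(tert-butyldimethylsilyl)oxy]-1-hydroxy-2-oxocyclohex-3-en-1-yl]methyl benzoate
Conditions: BzCl, pyridine, DMAP (cat.), CH2Cl2, 0 °C to rt
Reagents that add atoms: benzoyl chloride, O=C(Cl)c1ccccc1
Why: DMAP-catalysed acylation distinguishes the secondary C6–OH from the tertiary α-ketol hydroxyl on steric grounds.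

**Step 11**
Reactants: 15 silylated dibenzoate
Product: 16 [(1R,5R,6S)-6-(benzoyloxy)-1,5-dihydroxy-2-oxocyclohex-3-en-1-yl]methyl benzoate (target)
Conditions: HF·pyridine, THF/pyridine, 0 °C to rt
Reagents that add atoms: none
Why: Fluoride-mediated desilylation in an acidic medium avoids the base-induced benzoyl shift from O6 to O5 and the β-elimination of the sensitive γ-hydroxy enone.

**Compound list**

1 | cis-2-phenyl-1,3-dioxan-5-ol | O[C@H]1CO[C@@H](c2ccccc2)OC1 | starting material
2 | 2-phenyl-1,3-dioxan-5-one | O=C1COC(c2ccccc2)OC1 | intermediate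
3 | acrolein | C=CC=O | starting material
4 | 3-chloro-2-(phenylselanyl)propanal (racemic) | O=CC(CCl)[Se]c1ccccc1 | intermediate
5 | 2-(phenylselanyl)prop-2-enal | C=C([Se]c1ccccc1)C=O | intermediate
6 | 3-[(2R,4R)-5-oxo-2-phenyl-1,3-dioxan-4-yl]-2-(phenylselanyl)propanal (epimerisable at the selenium-bearing carbon) | O=CC([Se]c1ccccc1)C[C@H]1O[C@H](c2ccccc2)OCC1=O | intermediate
7 | (1R,3S,5S,6S,7R)-6-hydroxy-3-phenyl-7-(phenylselanyl)-2,4-dioxabicyclo[3.3.1]nonan-9-one | O=C1[C@H]2C[C@@H]([Se]c3ccccc3)[C@@H](O)[C@@H]1O[C@@H](c1ccccc1)O2 | intermediate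
8 | (1R,3S,5S,6S,7R)-6-[(tert-butyldimethylsilyl)oxy]-3-phenyl-7-(phenylselanyl)-2,4-dioxabicyclo[3.3.1]nonan-9-one | O=C1[C@H]2C[C@@H]([Se]c3ccccc3)[C@@H](O[Si](C)(C)C(C)(C)C)[C@@H]1O[C@@H](c1ccccc1)O2 | intermediate
9 | selenoxide of 8 (7-benzeneseleninyl compound, either configuration at selenium) | O=C1[C@H]2C[C@@H]([Se](=O)c3ccccc3)[C@@H](O[Si](C)(C)C(C)(C)C)[C@@H]1O[C@@H](c1ccccc1)O2 | intermediate
10 | (1S,3S,5R,8R)-8-[(tert-butyldimethylsilyl)oxy]-3-phenyl-2,4-dioxabicyclo[3.3.1]non-6-en-9-one | O=C1[C@H]2C=C[C@@H](O[Si](C)(C)C(C)(C)C)[C@@H]1O[C@@H](c1ccccc1)O2 | intermediate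
11 | (1S,3S,5R,8R,9S)-8-[(tert-butyldimethylsilyl)oxy]-3-phenylspiro[2,4-dioxabicyclo[3.3.1]non-6-ene-9,2'-oxirane] | C1O[C@]12[C@H]3C=C[C@@H](O[Si](C)(C)C(C)(C)C)[C@@H]2O[C@@H](c2ccccc2)O3 | intermediate
12 | [(1S,3S,5R,8R,9S)-8-[(tert-butyldimethylsilyl)oxy]-9-hydroxy-3-phenyl-2,4-dioxabicyclo[3.3.1]non-6-en-9-yl]methyl benzoate | O=C(OC[C@]1(O)[C@H]2C=C[C@@H](O[Si](C)(C)C(C)(C)C)[C@@H]1O[C@@H](c1ccccc1)O2)c1ccccc1 | intermediate
13 | [(1S,2R,5R,6S)-5-[(tert-butyldimethylsilyl)oxy]-1,2,6-trihydroxycyclohex-3-en-1-yl]methyl benzoate | O=C(OC[C@]1(O)[C@H](O)C=C[C@@H](O[Si](C)(C)C(C)(C)C)[C@@H]1O)c1ccccc1 | intermediate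
14 | [(1R,5R,6S)-5-[(tert-butyldimethylsilyl)oxy]-1,6-dihydroxy-2-oxocyclohex-3-en-1-yl]methyl benzoate | O=C(OC[C@]1(O)C(=O)C=C[C@@H](O[Si](C)(C)C(C)(C)C)[C@@H]1O)c1ccccc1 | intermediate
15 | [(1R,5R,6S)-6-(benzoyloxy)-5-[(tert-butyldimethylsilyl)oxy]-1-hydroxy-2-oxocyclohex-3-en-1-yl]methyl benzoate | O=C(OC[C@]1(O)C(=O)C=C[C@@H](O[Si](C)(C)C(C)(C)C)[C@@H]1OC(=O)c1ccccc1)c1ccccc1 | intermediate
16 | [(1R,5R,6S)-6-(benzoyloxy)-1,5-dihydroxy-2-oxocyclohex-3-en-1-yl]methyl benzoate | O=C(OC[C@]1(O)C(=O)C=C[C@@H](O)[C@@H]1OC(=O)c1ccccc1)c1ccccc1 | target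

**Step count**

- Total step count: 11.
- Longest linear sequence: 10 (step 1 or step 2, then steps 3 to 11).

**Steps most likely to fail**

**Step 3 (proposed new method).**
- What may go wrong: the enamine may add to the enal carbonyl or the enal may oligomerise. The catalyst may be tied up by the aldehyde. Enantioselectivity may erode, because the ring-closing enamine has to react on the face that the catalyst does not favour.
- Fallback, from 2 back to 7, by known reaction types:
  - 2 is condensed with pyrrolidine to the enamine 1-(2-phenyl-4H-1,3-dioxin-5-yl)pyrrolidine F1.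
  - A Stork enamine Michael addition to 5 and buffered aqueous hydrolysis should give the racemic keto aldehyde F2.
  - Piperidinium acetate should close it by intramolecular aldol addition to the racemic ketol F3.
  - A lipase-catalysed kinetic resolution (Candida antarctica lipase B or a screened alternative, vinyl acetate, MTBE) is chosen so that the unwanted enantiomer is converted into its acetate F4 and 7 is left as the free alcohol.

**Step 6.**
- What may go wrong: facial selectivity may be poor or reversed if the dioxane ring leaves its chair form and covers the face over the ring oxygen atoms.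
- Fallback, from 10 back to 11: Wittig methylenation with Ph3P=CH2 should give the 9-methylidene compound F5. Buffered mCPBA epoxidation of this 1,1-disubstituted exocyclic alkene then brings oxygen rather than carbon to whichever face is open. This gives the configuration at the spiro carbon opposite to that of the ylide route, and so corrects a wrong-face methylene transfer.

**Step 10.**
- What may go wrong: acylation of the C6 hydroxyl, flanked by the OTBS group and the quaternary carbon, may be slow. It would then compete with base-induced elimination, aromatisation or benzoyl migration in the enone.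
- Fallback, from 13 back to 15, placing the benzoylation before the enone exists:
  - Selective silylation of the less hindered allylic C2 hydroxyl (TESCl, imidazole, low temperature) should give the C2 triethylsilyl ether F6.
  - Benzoylation at O6 (BzCl, DMAP) should give the dibenzoate F7.
  - Dilute aqueous AcOH should remove only the triethylsilyl group, giving the allylic alcohol F8.
  - Dess–Martin oxidation should then give 15.

**Further compounds**

F1 | step 3 | 1-(2-phenyl-4H-1,3-dioxin-5-yl)pyrrolidine | C1CCN(C1)C1=COC(c2ccccc2)OC1
F2 | step 3 | racemic keto aldehyde (racemate of 6) | O=CC([Se]c1ccccc1)CC1OC(c2ccccc2)OCC1=O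
F3 | step 3 | racemic ketol (racemate of 7, same relative configuration) | O=C1C2CC([Se]c3ccccc3)C(O)C1OC(c1ccccc1)O2
F4 | step 3 | acetate of the enantiomer of 7 | O=C1[C@@H]2C[C@H]([Se]c3ccccc3)[C@H](OC(C)=O)[C@H]1O[C@H](c1ccccc1)O2
F5 | step 6 | 9-methylidene analogue of 10 (spatial arrangement at the stereocentres as in 10) | C=C1[C@H]2C=C[C@@H](O[Si](C)(C)C(C)(C)C)[C@@H]1O[C@@H](c1ccccc1)O2
F6 | step 10 | C2 triethylsilyl ether of 13 | O=C(OC[C@]1(O)[C@H](O[Si](CC)(CC)CC)C=C[C@@H](O[Si](C)(C)C(C)(C)C)[C@@H]1O)c1ccccc1
F7 | step 10 | O6 benzoate of F6 | O=C(OC[C@]1(O)[C@H](O[Si](CC)(CC)CC)C=C[C@@H](O[Si](C)(C)C(C)(C)C)[C@@H]1OC(=O)c1ccccc1)c1ccccc1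
F8 | step 10 | C2 allylic alcohol from F7 | O=C(OC[C@]1(O)[C@H](O)C=C[C@@H](O[Si](C)(C)C(C)(C)C)[C@@H]1OC(=O)c1ccccc1)c1ccccc1
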